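## Structural features

The target is a C25 chain with three heterocycles: a 3-methylbut-2-en-4-olide (lactone carbonyl C1, methyl-bearing C2, C3, oxygen-bearing C4), a 2,4-disubstituted furan (ring A) and a 3-monosubstituted furan (ring B). C4 of the lactone is joined by an exocyclic double bond to C5; then follow C6 (methyl-bearing, the only stereocentre), the C7 methylene, the diene C8=C9–C10(CH3)=C11 and the C12–C13 ethylene, which ends on C4 of ring A, whose C2 is tied through one CH2 to C3 of ring B. Re-reading the line notation gives the ring oxygen and C6 on opposite sides of C4=C5 (E), both chain alkenes E, and C6 as S (C5 > C7 > CH3). No two stereocentres are adjacent; C6 stands alone, allylic to the ylidene lactone, so its hydrogen becomes vinylogously acidic once C4=C5 exists and late base must be avoided. Fragile elements are the two electron-rich furans and the doubly activated CH2 between them (acid, oxidants, electrophiles), the light-sensitive polyene, and above all the E-ylidene butenolide, which is the less stable geometric isomer. The real difficulties are two: the unsymmetrical bis-furan with the 2,4-pattern on ring A, which neither electrophilic substitution (it prefers the α-carbon next to the alkyl group) nor simple lithiation of a 3-alkylfuran delivers cleanly, and the kinetic control of the E geometry at C4=C5. The key step exploits the fact that C2 of ring A, the carbon carrying the bridging CH2, is the α-CH of a 3-alkylfuran remote from the alkyl group, the sterically most open C–H bond of that ring.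

## Logic of the disconnections

**20 to 19.** The C4=C5 π bond is replaced by C4–H and C5–OH. The E alkene is the less stable isomer and cannot be left to equilibration, whereas a stereospecific anti elimination turns relative configuration into geometry. The geometric problem thus becomes one of simple diastereoselection a step earlier. The forward step must be a concerted anti loss of H and activated OH from the erythro isomer 19, with no stepwise route through the dienolate and no isomerisation of 20 afterwards.

**19 to 15 and 17 (17 from 16).** The C4–C5 σ bond is cut. This removes the whole lactone as a five-carbon nucleophile that is one silylation away from commercial 16. Three stereocentres in 19 fall to one in 15. The addition must go through the γ-carbon of 17, be erythro-selective, and be mild enough not to epimerise C6 of 15. The sense at C5 relative to C6 is irrelevant, because C4 and C5 both become sp2.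

**15 to 14, and 14 to 11 and 12 (through 13).** After C5 is adjusted from aldehyde to methyl ester, the sp3–sp2 bond C7–C8 is cut. The cut lies one carbon away from C6, so the stereocentre is bought with 12 and is never a reacting centre. Because the ester carbon of 12 becomes C5 and its bromomethyl carbon C7, the R enantiomer of 12 is the one that gives 6S. Carrying C5 at the ester level rather than as a protected alcohol saves four operations (silylation, ester reduction, halogenation, desilylation and oxidation are replaced by one reduction). The forward steps need zinc insertion into 12, a coupling that keeps both alkene geometries of 11, and a reduction of 14 that stops at 15.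

**11 to 10, 10 to 9, 9 to 8.** C8=C9 is cut by a one-carbon iodo-olefination and C10=C11 by a stabilised-ylide olefination; the aldehyde carbon of 9 is then masked as in 8. Both olefinations are E-selective by mechanism. The whole diene is reduced to a propanal chain on ring A. The unmasking of 8 must be mild enough for the bis-furan.

**8 to 4 and 6 (through 7).** This is the strategic cut, between C2 of ring A and the bridging CH2. It divides the bis-furan into two 3-monosubstituted furans, so no 2,4-disubstituted furan has to be made by ring synthesis. The forward step must borylate 4 only at the α-CH remote from the chain, stop at mono-borylation, and have no active boron left when 6 enters, since ring B has two free α-CH bonds. The sp2–sp3 coupling must also outrun loss of boron from 7. The diethyl acetal in 4 is kept deliberately: it is inert to the iridium boryl catalyst and to phosphate, it arrives with commercial 1, and it is the aldehyde mask removed by the weakest acid.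

**4 to 1 and 2 (through 3); 6 to 5.** The bond between C4 of ring A and C13 is cut as an sp2–sp3 bond, made by hydroboration of 1 and alkyl cross-coupling with 2. 6 is the bromide of commercial 5 and is made just before use. Every starting material is then a catalogue compound.

## Other disconnections considered

**Alternative 1:** The cut goes through ring A itself. The O–C2 bond is opened to the acyclic Z-enynol A1, (2Z)-2-[2-(1,3-dioxolan-2-yl)ethyl]-5-(furan-3-yl)pent-2-en-4-yn-1-ol. In the forward step Ph3PAuNTf2 (monovalent gold) would activate the alkyne of A1, the hydroxyl would attack 5-exo-dig, and the exocyclic alkene would shift into the ring, giving the furan A2 with the bridging CH2 already in place.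
- In its favour: the 2,4-pattern is fixed by connectivity, so no regioisomer can arise. On this point it is better than the chosen plan, which relies on steric discrimination between two α-CH bonds. It is also a pure isomerisation with no by-product and no boronate to lose, so it is better in atom economy.
- Against it here: A1 is not commercial and would need its own assembly around a stereodefined Z-trisubstituted alkene, an estimated four to five operations. Ring B would sit directly on a gold-activated alkyne and could compete as a nucleophile. The dioxolane of A2 needs stronger acid for removal than the diethyl acetal of 8.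
- Comparison: structurally both plans converge on the same bis-furan propanal equivalent (A2 or 8) and the rest of the route would be identical. Mechanistically it is ring construction by C–O bond formation against C–H functionalisation of intact commercial rings. In step economy the chosen plan reaches 8 in three operations, two in the longest line, and is expected to be shorter.

**Alternative 2:** The cut is C7–C8, the same bond as in step 7. The half ester A3, (3S)-4-methoxy-3-methyl-4-oxobutanoic acid, would be activated as its N-hydroxyphthalimide ester A4. Under constant-current electrolysis with NiCl2·glyme and 2,2'-bipyridine (divalent nickel reduced at the cathode, sacrificial magnesium anode) A4 would lose CO2, and the primary C7 radical would be captured by the alkenylnickel species from dienyl iodide A5 (identical with 11), giving ester A6 (identical with 14).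
- In its favour: no organozinc reagent has to be prepared, carboxylic acids are robust feedstocks, and the radical is one carbon away from C6. On stereochemical integrity and on the structure reached it is the equal of the chosen step.
- Against it here: A3 must carry the ester on the carbonyl next to the methyl group, the regiochemistry not favoured by simple anhydride opening, and needs an extra activation to A4. A5 is a sensitive dienyl iodide that could homocouple or lose geometry under reducing, radical-generating conditions, and an electrolysis cell is needed.
- Comparison: mechanistically it is one-electron nickel chemistry against two-electron zinc/palladium chemistry. In step economy it is one operation longer, or equal if A3 can be bought. It leaves the bis-furan problem untouched, so it could only replace step 7, not the key step.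

**Alternative 3:** The cut is C4–C5. Fluoride-promoted addition of silyloxyfuran A8 (identical with 17) through its 5-position to aldehyde A7 (identical with 15) would give the erythro hydroxy butenolide A9 (identical with 19), whose anti dehydration programmes the E alkene.
- In its favour: it is the most convergent way to bring in the lactone, and it sets up the alkene geometry that nothing else in the molecule can control. On this point it is better than anything the borylation offers, and the chosen plan adopts it unchanged as step 10.
- Against it as the strategic centre: the erythro preference is a kinetic, substrate-dependent one, two stereocentres are made only to be destroyed, and the step says nothing about the less precedented half of the molecule, the unsymmetrical bis-furan.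
- Comparison: structure and step economy are identical, because the step is contained in the chosen route. The only difference is which step carries the strategy, and the ring A problem is judged the one that decides the length of the synthesis.

Key step: step 3

Remark: both erythro adducts (either sense at C5 relative to C6) lead to 20 because C4 and C5 lose their configuration in step 11; 19 is drawn as the Felkin-type isomer expected to predominate.

## Route

Step 1
Reactants: 1 acrolein diethyl acetal (3,3-diethoxyprop-1-ene); 2 3-bromofuran
Product: 4 3-(3,3-diethoxypropyl)furan, via B-(3,3-diethoxypropyl)-9-BBN 3 (not isolated)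
Conditions: 9-BBN, THF, 0 °C to rt; then 2, PdCl2(dppf) (3 mol%), aq. K3PO4, THF/DMF, 60 °C
Reagents that add atoms: 9-borabicyclo[3.3.1]nonane, B1C2CCCC1CCC2 (its boron and ring are held in 3 only; nothing of it remains in 4)
Why: Anti-Markovnikov hydroboration puts boron on the terminal carbon of 1, and the B-alkyl Suzuki–Miyaura coupling then joins that sp3 carbon to C3 of the furan; the acetal is inert to borane, palladium and base.

Step 2
Reactants: 5 furan-3-ylmethanol
Product: 6 3-(bromomethyl)furan
Conditions: PBr3 (0.4 equiv), Et2O, 0 °C; used at once as a cold ethereal solution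
Reagents that add atoms: phosphorus tribromide, BrP(Br)Br
Why: The primary heterobenzylic alcohol is converted through its phosphite ester into the bromide by SN2 displacement at 0 °C; the product is not stored because furfuryl-type bromides polymerise.

Step 3
Reactants: 4 3-(3,3-diethoxypropyl)furan; 6 3-(bromomethyl)furan
Product: 8 4-(3,3-diethoxypropyl)-2-(furan-3-ylmethyl)furan, via furan-2-yl pinacol boronate 7 (not isolated)
Conditions: [Ir(OMe)(cod)]2 (1.5 mol%), 4,4'-di-tert-butyl-2,2'-bipyridine (3 mol%), B2pin2 (0.5 equiv), THF, rt; then 6 (0.9 equiv), Pd(PPh3)4 (5 mol%), K3PO4 (3 equiv), H2O, 60 °C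
Reagents that add atoms: bis(pinacolato)diboron, CC1(C)OB(OC1(C)C)B1OC(C)(C)C(C)(C)O1 (its boryl group is held in 7 only; nothing of it remains in 8)
Why: B2pin2 and the bipyridine convert the precatalyst into a trivalent tris(boryl)iridium complex, which cleaves a furan C–H bond and releases the aryl boronate by C–B reductive elimination; the HBpin formed re-enters the cycle, so half an equivalent of B2pin2 serves one equivalent of 4 and only H2 is lost. Of the two reactive α-CH bonds of 4, the one at C2 lies next to the acetal chain and is shielded against the crowded iridium centre, so boron should go to C5, which is C2 of ring A; the β-CH bonds are both less acidic and less accessible. Boron is the limiting component, which suppresses 2,5-diborylation and leaves no active boryl species when 6 arrives, important because ring B has two free α-CH bonds of its own. In the second stage zerovalent palladium adds oxidatively to the furfuryl-type C–Br bond of 6, the phosphate-activated boronate 7 transmetalates, and sp2–sp3 reductive elimination forms the ring A C2–CH2 bond. The closest known reaction type is the one-pot iridium C–H borylation/Suzuki–Miyaura sequence of 3-substituted furans and thiophenes with benzylic halides. No ring is closed and no stereocentre is formed. The selectivities needed are remote over adjacent α-borylation (steric demand of the catalyst against the C3 chain), mono- over diborylation (stoichiometry) and cross-coupling over protodeboronation of 7 (pinacol ester, moderate temperature, fast oxidative addition of the activated bromide); the acetal is inert to both catalysts and to base.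

Step 4
Reactants: 8 4-(3,3-diethoxypropyl)-2-(furan-3-ylmethyl)furan
Product: 9 3-[5-(furan-3-ylmethyl)furan-3-yl]propanal
Conditions: AcOH/THF/H2O (3:1:1), 35 °C
Reagents that add atoms: water, O
Why: Acid-catalysed hydrolysis of an acyclic acetal through the oxocarbenium ion; a diethyl acetal cleaves in dilute acetic acid, conditions under which the furans and the bis-heteroaryl CH2 should survive.

Step 5
Reactants: 9 3-[5-(furan-3-ylmethyl)furan-3-yl]propanal
Product: 10 (2E)-5-[5-(furan-3-ylmethyl)furan-3-yl]-2-methylpent-2-enal
Conditions: Ph3P=C(CH3)CHO (1.3 equiv), toluene, 80 °C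
Reagents that add atoms: 2-(triphenylphosphoranylidene)propanal, CC(C=O)=P(c1ccccc1)(c1ccccc1)c1ccccc1
Why: Wittig reaction of a formyl-stabilised ylide, which is reversible up to the oxaphosphetane and gives the E-trisubstituted enal; the product enal is much less electrophilic than 9, so a second olefination is slow.

Step 6
Reactants: 10 (2E)-5-[5-(furan-3-ylmethyl)furan-3-yl]-2-methylpent-2-enal
Product: 11 2-(furan-3-ylmethyl)-4-[(3E,5E)-6-iodo-4-methylhexa-3,5-dien-1-yl]furan
Conditions: CrCl2 (6 equiv), CHI3 (2 equiv), THF/1,4-dioxane (1:6), 0 °C to rt, dark
Reagents that add atoms: iodoform, IC(I)I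
Why: Takai iodo-olefination: the geminal dichromium carbenoid formed from CHI3 and CrCl2 adds to the aldehyde and eliminates to the E-iodoalkene; the reagent is selective for aldehydes and leaves the furans and the trisubstituted alkene alone.

Step 7
Reactants: 11 2-(furan-3-ylmethyl)-4-[(3E,5E)-6-iodo-4-methylhexa-3,5-dien-1-yl]furan; 12 methyl (2R)-3-bromo-2-methylpropanoate
Product: 14 methyl (2S,4E,6E)-9-[5-(furan-3-ylmethyl)furan-3-yl]-2,6-dimethylnona-4,6-dienoate, via (2R)-3-methoxy-2-methyl-3-oxopropylzinc bromide 13 (not isolated)
Conditions: 12, Zn dust (activated with BrCH2CH2Br and Me3SiCl), LiCl, THF, 40 °C; then 11, Pd(PPh3)4 (5 mol%), THF/DMA, rt to 40 °C, dark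
Reagents that add atoms: zinc, [Zn] (held in 13 only; nothing of it remains in 14)
Why: LiCl-assisted insertion of zinc into the C–Br bond gives the zinc homoenolate 13, whose stereocentre is not the metal-bearing carbon and is therefore configurationally safe; Negishi coupling (oxidative addition of zerovalent palladium to the C–I bond of 11, transmetalation, reductive elimination) forms C7–C8 with retention of both alkene geometries. The descriptor changes from R to S only because the substituent priorities change.

Step 8
Reactants: 14 methyl (2S,4E,6E)-9-[5-(furan-3-ylmethyl)furan-3-yl]-2,6-dimethylnona-4,6-dienoate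
Product: 15 (2S,4E,6E)-9-[5-(furan-3-ylmethyl)furan-3-yl]-2,6-dimethylnona-4,6-dienal
Conditions: i-Bu2AlH (1.1 equiv), CH2Cl2, −78 °C; MeOH, then aq. KNaC4H4O6; used without delay
Reagents that add atoms: none
Why: Partial ester reduction: at −78 °C the tetrahedral aluminium hemiacetal of the α-branched ester is stable and collapses to 15 only on work-up; the neutral tartrate work-up and immediate use protect the α-stereocentre C6.

Step 9
Reactants: 16 3-methylfuran-2(5H)-one
Product: 17 trimethyl[(3-methylfuran-2-yl)oxy]silane
Conditions: Me3SiCl, Et3N, CH2Cl2, 0 °C to rt; distilled
Reagents that add atoms: chlorotrimethylsilane, C[Si](C)(C)Cl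
Why: Soft enolisation of the butenolide at its γ-CH2 and O-silylation give the aromatic 2-silyloxyfuran (silyl dienol ether formation).

Step 10
Reactants: 15 (2S,4E,6E)-9-[5-(furan-3-ylmethyl)furan-3-yl]-2,6-dimethylnona-4,6-dienal; 17 trimethyl[(3-methylfuran-2-yl)oxy]silane
Product: 19 (5S)-5-[(1R,2S,4E,6E)-9-[5-(furan-3-ylmethyl)furan-3-yl]-1-hydroxy-2,6-dimethylnona-4,6-dien-1-yl]-3-methylfuran-2(5H)-one, via O-trimethylsilyl adduct 18 (not isolated)
Conditions: Bu4NF (10 mol%, dried), THF, −78 °C; then citric acid, MeOH/H2O, 0 °C; threo isomers removed by chromatography
Reagents that add atoms: none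
Why: Fluoride turns 17 into a naked ammonium dienolate that adds through its γ-carbon to 15 in an open, non-chelated transition state (vinylogous Mukaiyama-type aldol), which should place ring oxygen and new hydroxyl in the erythro relation; silyl transfer gives 18 and mild acid frees 19. The C4/C5 relative configuration is set by the open transition state and the sense at C5 relative to C6 by Felkin–Anh control, which is immaterial for step 11; −78 °C and catalytic fluoride should leave C6 untouched.

Step 11
Reactants: 19 (5S)-5-[(1R,2S,4E,6E)-9-[5-(furan-3-ylmethyl)furan-3-yl]-1-hydroxy-2,6-dimethylnona-4,6-dien-1-yl]-3-methylfuran-2(5H)-one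
Product: 20 (5E)-5-[(2S,4E,6E)-9-[5-(furan-3-ylmethyl)furan-3-yl]-2,6-dimethylnona-4,6-dien-1-ylidene]-3-methylfuran-2(5H)-one
Conditions: PPh3 (1.5 equiv), EtO2C–N=N–CO2Et (1.5 equiv), THF, −20 °C to rt, dark
Reagents that add atoms: none
Why: Mitsunobu-type dehydration: the hydroxyl of 19 becomes an oxyphosphonium leaving group with retention, and the hydrazide base removes the acidic C4 hydrogen antiperiplanar to it (E2), so the erythro configuration is translated into the E alkene with C3 and C6 cis. C6 is not a reacting centre, and the product is kept from light, acid and base.

## Compound list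

1 | acrolein diethyl acetal (3,3-diethoxyprop-1-ene) | C=CC(OCC)OCC | starting material
2 | 3-bromofuran | Brc1ccoc1 | starting material
3 | 9-(3,3-diethoxypropyl)-9-borabicyclo[3.3.1]nonane | CCOC(CCB1C2CCCC1CCC2)OCC | intermediate (not isolated)
4 | 3-(3,3-diethoxypropyl)furan | CCOC(CCc1ccoc1)OCC | intermediate
5 | furan-3-ylmethanol | OCc1ccoc1 | starting material
6 | 3-(bromomethyl)furan | BrCc1ccoc1 | intermediate
7 | 2-[4-(3,3-diethoxypropyl)furan-2-yl]-4,4,5,5-tetramethyl-1,3,2-dioxaborolane | CCOC(CCc1coc(B2OC(C)(C)C(C)(C)O2)c1)OCC | intermediate (not isolated)
8 | 4-(3,3-diethoxypropyl)-2-(furan-3-ylmethyl)furan | CCOC(CCc1coc(Cc2ccoc2)c1)OCC | intermediate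
9 | 3-[5-(furan-3-ylmethyl)furan-3-yl]propanal | O=CCCc1coc(Cc2ccoc2)c1 | intermediate
10 | (2E)-5-[5-(furan-3-ylmethyl)furan-3-yl]-2-methylpent-2-enal | O=C/C(C)=C/CCc1coc(Cc2ccoc2)c1 | intermediate
11 | 2-(furan-3-ylmethyl)-4-[(3E,5E)-6-iodo-4-methylhexa-3,5-dien-1-yl]furan | I/C=C/C(C)=C/CCc1coc(Cc2ccoc2)c1 | intermediate
12 | methyl (2R)-3-bromo-2-methylpropanoate | COC(=O)[C@@H](C)CBr | starting material
13 | [(2R)-3-methoxy-2-methyl-3-oxopropyl]zinc bromide | COC(=O)[C@@H](C)C[Zn]Br | intermediate (not isolated)
14 | methyl (2S,4E,6E)-9-[5-(furan-3-ylmethyl)furan-3-yl]-2,6-dimethylnona-4,6-dienoate | COC(=O)[C@@H](C)C/C=C/C(C)=C/CCc1coc(Cc2ccoc2)c1 | intermediate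
15 | (2S,4E,6E)-9-[5-(furan-3-ylmethyl)furan-3-yl]-2,6-dimethylnona-4,6-dienal | O=C[C@@H](C)C/C=C/C(C)=C/CCc1coc(Cc2ccoc2)c1 | intermediate
16 | 3-methylfuran-2(5H)-one | CC1=CCOC1=O | starting material
17 | trimethyl[(3-methylfuran-2-yl)oxy]silane | Cc1ccoc1O[Si](C)(C)C | intermediate
18 | (5S)-5-[(1R,2S,4E,6E)-9-[5-(furan-3-ylmethyl)furan-3-yl]-2,6-dimethyl-1-(trimethylsilyloxy)nona-4,6-dien-1-yl]-3-methylfuran-2(5H)-one | CC1=C[C@@H]([C@H](O[Si](C)(C)C)[C@@H](C)C/C=C/C(C)=C/CCc2coc(Cc3ccoc3)c2)OC1=O | intermediate (not isolated)
19 | (5S)-5-[(1R,2S,4E,6E)-9-[5-(furan-3-ylmethyl)furan-3-yl]-1-hydroxy-2,6-dimethylnona-4,6-dien-1-yl]-3-methylfuran-2(5H)-one | CC1=C[C@@H]([C@H](O)[C@@H](C)C/C=C/C(C)=C/CCc2coc(Cc3ccoc3)c2)OC1=O | intermediate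
20 | (5E)-5-[(2S,4E,6E)-9-[5-(furan-3-ylmethyl)furan-3-yl]-2,6-dimethylnona-4,6-dien-1-ylidene]-3-methylfuran-2(5H)-one | CC1=C/C(=C\[C@@H](C)C/C=C/C(C)=C/CCc2coc(Cc3ccoc3)c2)OC1=O | target

## Step count and least certain steps

Total: 11 steps. Longest linear sequence: 9 steps (1, 3, 4, 5, 6, 7, 8, 10, 11) from 1 and 2.

**Step 3 (key step).** The borylation may discriminate incompletely between the two α-CH bonds of 4 or run on to diborylation. In the second stage, hydrolytic loss of boron from 7 or solvolysis of 6 in the warm aqueous base may outrun transmetalation. The fallback sets out from 4 and 5 and returns at 8. The borylation is run alone and 7 is isolated through a short silica plug, which also allows a regioisomer to be removed. 5 is converted with methyl chloroformate and pyridine into furan-3-ylmethyl methyl carbonate F1, a storable electrophile. 7 and F1 are then coupled under anhydrous conditions with Pd(OAc)2/1,5-bis(diphenylphosphino)pentane and little or no added base. Ionisation and decarboxylation of F1 give a (furylmethyl)palladium methoxide whose methoxide activates 7, so neither aqueous base nor the labile bromide is needed.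

**Step 7.** Zinc insertion into 12 may be slow, or the ester-chelated homoenolate 13 may transmetalate sluggishly, which gives 11 time to homocouple or lose alkene geometry. The fallback sets out from 11 and returns at 15, replacing steps 7 and 8. The C5–C7 unit is brought in as a non-chelating silyl ether. Commercial (2R)-3-bromo-2-methylpropan-1-ol F2 is silylated (t-BuMe2SiCl, imidazole) to [(2R)-3-bromo-2-methylpropoxy](tert-butyl)dimethylsilane F3. LiCl-assisted zinc insertion gives the alkylzinc bromide F4, and Negishi coupling with 11 gives the silyl ether F5. Bu4NF frees the alcohol F6, and Dess–Martin oxidation gives 15.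

**Step 8.** The reduction may run on to the primary alcohol or stop short, and C6 may epimerise during work-up or chromatography. The fallback sets out from 14 and returns at 15. 14 is converted with MeNH(OMe)·HCl and i-PrMgCl (THF, −20 °C) into the N-methoxy-N-methylamide F7. Its chelated aluminium adduct with i-Bu2AlH at −78 °C cannot be reduced further and releases 15 only on work-up.

**Step 10.** Simple diastereoselection (erythro against threo) may be poor, attack may occur through the α- instead of the γ-carbon of 17, and fluoride may epimerise 15.

**Step 11.** Stereospecificity may be lost through a stepwise E1cB elimination via the dienolate, 20 may isomerise from E to Z under the influence of light, acid or phosphine, and the hydrazide base may epimerise C6. The fallback sets out from 19 and returns at 20. 19 is converted at −78 °C with Tf2O and pyridine into the triflate F8. Pyridine removes the C4 hydrogen antiperiplanar to the sulfonate (E2) in the cold, with no phosphine and no hydrazide anion present.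

## Further compounds

F1 | step 3 | furan-3-ylmethyl methyl carbonate | COC(=O)OCc1ccoc1
F2 | step 7 | (2R)-3-bromo-2-methylpropan-1-ol | OC[C@@H](C)CBr
F3 | step 7 | [(2R)-3-bromo-2-methylpropoxy](tert-butyl)dimethylsilane | CC(C)(C)[Si](C)(C)OC[C@@H](C)CBr
F4 | step 7 | [(2R)-3-{[tert-butyl(dimethyl)silyl]oxy}-2-methylpropyl]zinc bromide | CC(C)(C)[Si](C)(C)OC[C@@H](C)C[Zn]Br
F5 | step 7 | tert-butyl{[(2S,4E,6E)-9-[5-(furan-3-ylmethyl)furan-3-yl]-2,6-dimethylnona-4,6-dien-1-yl]oxy}dimethylsilane | CC(C)(C)[Si](C)(C)OC[C@@H](C)C/C=C/C(C)=C/CCc1coc(Cc2ccoc2)c1
F6 | step 7 | (2S,4E,6E)-9-[5-(furan-3-ylmethyl)furan-3-yl]-2,6-dimethylnona-4,6-dien-1-ol | OC[C@@H](C)C/C=C/C(C)=C/CCc1coc(Cc2ccoc2)c1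
F7 | step 8 | (2S,4E,6E)-9-[5-(furan-3-ylmethyl)furan-3-yl]-N-methoxy-N,2,6-trimethylnona-4,6-dienamide | CON(C)C(=O)[C@@H](C)C/C=C/C(C)=C/CCc1coc(Cc2ccoc2)c1
F8 | step 11 | (1R,2S,4E,6E)-9-[5-(furan-3-ylmethyl)furan-3-yl]-2,6-dimethyl-1-[(2S)-4-methyl-5-oxo-2,5-dihydrofuran-2-yl]nona-4,6-dien-1-yl trifluoromethanesulfonate | CC1=C[C@@H]([C@H](OS(=O)(=O)C(F)(F)F)[C@@H](C)C/C=C/C(C)=C/CCc2coc(Cc3ccoc3)c2)OC1=O
A1 | alternative 1 | (2Z)-2-[2-(1,3-dioxolan-2-yl)ethyl]-5-(furan-3-yl)pent-2-en-4-yn-1-ol | OC/C(=C\C#Cc1ccoc1)CCC1OCCO1
A2 | alternative 1 | 2-(furan-3-ylmethyl)-4-[2-(1,3-dioxolan-2-yl)ethyl]furan | C1COC(CCc2coc(Cc3ccoc3)c2)O1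
A3 | alternative 2 | (3S)-4-methoxy-3-methyl-4-oxobutanoic acid | COC(=O)[C@@H](C)CC(O)=O
A4 | alternative 2 | 4-(1,3-dioxoisoindolin-2-yl) 1-methyl (2S)-2-methylbutanedioate | COC(=O)[C@@H](C)CC(=O)ON1C(=O)c2ccccc2C1=O
A5 | alternative 2 | 2-(furan-3-ylmethyl)-4-[(3E,5E)-6-iodo-4-methylhexa-3,5-dien-1-yl]furan | I/C=C/C(C)=C/CCc1coc(Cc2ccoc2)c1
A6 | alternative 2 | methyl (2S,4E,6E)-9-[5-(furan-3-ylmethyl)furan-3-yl]-2,6-dimethylnona-4,6-dienoate | COC(=O)[C@@H](C)C/C=C/C(C)=C/CCc1coc(Cc2ccoc2)c1
A7 | alternative 3 | (2S,4E,6E)-9-[5-(furan-3-ylmethyl)furan-3-yl]-2,6-dimethylnona-4,6-dienal | O=C[C@@H](C)C/C=C/C(C)=C/CCc1coc(Cc2ccoc2)c1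
A8 | alternative 3 | trimethyl[(3-methylfuran-2-yl)oxy]silane | Cc1ccoc1O[Si](C)(C)C
A9 | alternative 3 | (5S)-5-[(1R,2S,4E,6E)-9-[5-(furan-3-ylmethyl)furan-3-yl]-1-hydroxy-2,6-dimethylnona-4,6-dien-1-yl]-3-methylfuran-2(5H)-one | CC1=C[C@@H]([C@H](O)[C@@H](C)C/C=C/C(C)=C/CCc2coc(Cc3ccoc3)c2)OC1=O
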